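**Plan**

- Locants follow the carbocycle: C1 (CHOAc), C4 (CHMe), C6 (C=O), C8 (C(OH)Me), C9=C10, C11 (O, iPr), C12, C13, C14 (O, Me); the ether oxygen bridges C11 and C14.
- Enabling feature: the β-hydroxy ketone C6(=O)–C7H2–C8(OH)Me is the adduct of a C6 acyl anion and a C7–C8 2,2-disubstituted epoxide. The fully substituted C11 blocks SN2′ entry at C10, and the cis-oxolane ring with the E-C9=C10 alkene folds the chain so that C6 can reach C7.
- Cuts, in retro order: C6–C7 (14-membered carbocycle); C9=C10 (Julia–Kocienski); the C1 and C10 carbonyls rejoined as the C=C of a 7-oxabicyclo[2.2.1]heptene; its C1–C2 bond (Negishi).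
- Forward: the oxolane exists from the start as the ether bridge of 1,4-cineol-2-one made from (R)-terpinen-4-ol (1). Its enol triflate takes on the C2–C6 chain from methyl (R)-3-methylglutarate (2), ozonolysis opens the bicycle, (S)-2-methylglycidol (3) supplies C7–C9, and the carbocycle closes last.
- Stereochemistry: C11 from 1, with C14 cis to it by the bicycle; C4 from 2; C8 from 3; C1 by chelate-controlled reduction; the E-alkene from the Julia–Kocienski step.

Key step: step 18

Remark: methyl (R)-3-methylglutarate (2) is taken as the commercial enantiopure half-ester; C-locants below are those of the target carbocycle unless the 7-oxabicycloheptane is named.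

**Route**

Step 1
Reactants: 1 (R)-(−)-terpinen-4-ol
Product: 5 (1S,2R,4R)-1-methyl-4-(propan-2-yl)-7-oxabicyclo[2.2.1]heptan-2-ol, via cis-epoxy alcohol 4 (not isolated)
Conditions: VO(acac)2 (1 mol%), t-BuOOH (1.2 equiv), CH2Cl2, 0 °C → rt; then TsOH·H2O (5 mol%), rt
Reagents that add atoms: tert-butyl hydroperoxide, CC(C)(C)OO
Why: Hydroxyl-directed vanadium epoxidation delivers oxygen syn to the tertiary alcohol, and acid then lets that alcohol open the tertiary epoxide carbon across the ring (transannular epoxide opening), a sequence known for this very alcohol; the ether bridge fixes the future C11 and C14 substituents cis, and the carbinol centre formed is erased in step 2.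

Step 2
Reactants: 5 2-exo-hydroxy-1,4-cineole
Product: 6 (1S,4R)-1-methyl-4-(propan-2-yl)-7-oxabicyclo[2.2.1]heptan-2-one (1,4-cineol-2-one)
Conditions: TPAP (5 mol%), NMO (1.5 equiv), 4 Å MS, CH2Cl2, rt
Reagents that add atoms: none
Why: Ley–Griffith oxidation of the secondary alcohol removes the stray carbinol centre and leaves a ketone whose only enolisable position is the bicyclic C3 methylene, the future C10.

Step 3
Reactants: 6 1,4-cineol-2-one
Product: 7 (1S,4S)-1-methyl-4-(propan-2-yl)-7-oxabicyclo[2.2.1]hept-2-en-2-yl trifluoromethanesulfonate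
Conditions: KHMDS (1.1 equiv), THF, −78 °C; N-(5-chloro-2-pyridyl)triflimide (1.15 equiv), −78 → −30 °C
Reagents that add atoms: N-(5-chloropyridin-2-yl)bis(trifluoromethanesulfonyl)imide, Clc1ccc(nc1)N(S(=O)(=O)C(F)(F)F)S(=O)(=O)C(F)(F)F
Why: Enol triflate formation: deprotonation can only occur at the bicyclic C3, and enolates of 7-oxanorbornan-2-ones persist at −78 °C long enough for O-sulfonylation by the reactive pyridyl triflimide to outrun β-elimination of the ether bridge.

Step 4
Reactants: 2 methyl (R)-3-methylglutarate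
Product: 9 (S)-4-methyloxan-2-one, via hydroxy acid 8 (not isolated)
Conditions: LiBH4 (2.2 equiv), THF, 0 °C → rt; then 2 M HCl, rt
Reagents that add atoms: none
Why: Chemoselective borohydride reduction of the ester beside the inert lithium carboxylate followed by acid lactonisation is the standard conversion of this half-ester into the lactone, the stereocentre is untouched, and reducing the ester arm (not the acid arm) makes the acid carbon C6 and the ester carbon C2, which maps (R)-2 onto the (4S) centre.

Step 5
Reactants: 9 (S)-4-methyloxan-2-one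
Product: 10 ethyl (R)-5-bromo-3-methylpentanoate
Conditions: HBr (g), EtOH, 0 °C → rt
Reagents that add atoms: hydrogen bromide, Br; ethanol, CCO
Why: Acid-promoted opening of the δ-lactone by bromide at the O–CH2 carbon (SN2) with Fischer esterification in the same pot is a classical lactone to ω-bromo ester conversion, and the β-stereocentre cannot epimerise.

Step 6
Reactants: 10 ethyl (R)-5-bromo-3-methylpentanoate
Product: 11 (R)-5-bromo-3-methylpentanal
Conditions: DIBAL-H (1.05 equiv), CH2Cl2, −78 °C; MeOH, aq Rochelle salt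
Reagents that add atoms: none
Why: Partial ester reduction: the tetrahedral aluminate formed with DIBAL-H is stable at −78 °C and releases the aldehyde only on work-up, while the primary bromide is inert to the hydride at this temperature.

Step 7
Reactants: 11 (R)-5-bromo-3-methylpentanal
Product: 12 (R)-2-(4-bromo-2-methylbutyl)-1,3-dioxolane
Conditions: ethylene glycol (3 equiv), PPTS (5 mol%), benzene, reflux (Dean–Stark)
Reagents that add atoms: ethane-1,2-diol, OCCO
Why: Acid-catalysed acetalisation with azeotropic removal of water; C6 is carried as a dioxolane because a dithiane would not survive the ozonolysis and the sulfide oxidation ahead.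

Step 8
Reactants: 12 (R)-2-(4-bromo-2-methylbutyl)-1,3-dioxolane; 7 bicyclic enol triflate
Product: 14 2-[(2S)-2-methyl-4-[(1S,4S)-1-methyl-4-(propan-2-yl)-7-oxabicyclo[2.2.1]hept-2-en-2-yl]butyl]-1,3-dioxolane, via alkylzinc bromide 13 (not isolated)
Conditions: 12 (1.3 equiv), Zn dust (2 equiv), I2 (5 mol%), DMA, 80 °C; then 7 (1.0 equiv), PdCl2(dppf) (5 mol%), THF/DMA, 50 °C
Reagents that add atoms: none
Why: Negishi coupling: iodine-activated zinc inserts into the primary C–Br bond in DMA, and the alkylzinc bromide couples with the alkenyl triflate under Pd(dppf) catalysis, whose wide bite angle makes reductive elimination faster than β-hydride elimination, forming the C1–C2 bond with acetal and ether bridge untouched.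

Step 9
Reactants: 14 2-alkyl-7-oxabicycloheptene
Product: 16 (2S,5S)-5-[(4S)-5-(1,3-dioxolan-2-yl)-4-methylpentanoyl]-5-methyl-2-(propan-2-yl)oxolane-2-carbaldehyde, via ozonide 15 (not isolated)
Conditions: O3, CH2Cl2, −78 °C (Sudan III end point); then Me2S (5 equiv), −78 °C → rt; used without delay
Reagents that add atoms: ozone, [O-][O+]=O
Why: Ozonolysis with reductive work-up cleaves the strained, electron-rich trisubstituted alkene far faster than ozone attacks the acetal, and because both alkene carbons sat in one bridge of the bicycle the C1 ketone and the C10 aldehyde emerge cis on the oxolane.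

Step 10
Reactants: 16 keto aldehyde
Product: 17 (1R,4S)-5-(1,3-dioxolan-2-yl)-1-[(2S,5S)-5-(hydroxymethyl)-2-methyl-5-(propan-2-yl)oxolan-2-yl]-4-methylpentan-1-ol
Conditions: Zn(BH4)2 (2 equiv), Et2O, −30 → 0 °C; aq NH4Cl
Reagents that add atoms: none
Why: Chelation-controlled (Cram-chelate) ketone reduction: zinc binds the C1 carbonyl and the ring oxygen, the five-membered chelate is fused to the oxolane whose C13–C12 edge covers one face, so hydride should enter from the face of the C14 methyl and set (1R), while the C10 aldehyde is reduced in the same operation.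

Step 11
Reactants: 17 diol
Product: 18 tert-butyl{[(2S,5S)-5-[(1R,4S)-1-(tert-butyldimethylsilyloxy)-5-(1,3-dioxolan-2-yl)-4-methylpentyl]-5-methyl-2-(propan-2-yl)oxolan-2-yl]methoxy}dimethylsilane
Conditions: TBSOTf (2.5 equiv), 2,6-lutidine (4 equiv), CH2Cl2, −78 → 0 °C
Reagents that add atoms: tert-butyldimethylsilyl trifluoromethanesulfonate, CC(C)(C)[Si](C)(C)OS(=O)(=O)C(F)(F)F
Why: Silylation with the silyl triflate and a hindered pyridine base is the reliable way to cap the C1 carbinol next to the quaternary C14, the primary C10 hydroxyl being silylated along with it, and at low temperature the dioxolane is not activated.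

Step 12
Reactants: 18 bis-silyl ether
Product: 19 [(2S,5S)-5-[(1R,4S)-1-(tert-butyldimethylsilyloxy)-5-(1,3-dioxolan-2-yl)-4-methylpentyl]-5-methyl-2-(propan-2-yl)oxolan-2-yl]methanol
Conditions: HF·pyridine, pyridine, THF, 0 °C → rt
Reagents that add atoms: none
Why: Selective desilylation: under buffered HF the primary silyl ether is cleaved much faster than the secondary one wedged between C14 and the chain, and the acetal is stable in the pyridine-buffered medium.

Step 13
Reactants: 19 C10 primary alcohol
Product: 20 5-{[(2S,5S)-5-[(1R,4S)-1-(tert-butyldimethylsilyloxy)-5-(1,3-dioxolan-2-yl)-4-methylpentyl]-5-methyl-2-(propan-2-yl)oxolan-2-yl]methylsulfanyl}-1-phenyl-1H-tetrazole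
Conditions: 1-phenyl-1H-tetrazole-5-thiol (1.5 equiv), PPh3 (1.5 equiv), DIAD (1.5 equiv), THF, 0 → 45 °C
Reagents that add atoms: 1-phenyl-1H-tetrazole-5-thiol, Sc1nnnn1-c1ccccc1
Why: Mitsunobu thioetherification: the acidic thiol protonates the betaine and its soft thiolate displaces the alkoxyphosphonium at the primary C10, the only free hydroxyl, with mild heating to offset the neopentyl position; no stereocentre is involved.

Step 14
Reactants: 20 tetrazolyl sulfide
Product: 21 the corresponding sulfone, 5-{[...]methylsulfonyl}-1-phenyl-1H-tetrazole (C6 still a dioxolane)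
Conditions: (NH4)6Mo7O24·4H2O (0.2 equiv), 30% H2O2 (10 equiv), EtOH, 0 °C → rt
Reagents that add atoms: hydrogen peroxide, OO
Why: Molybdate-catalysed peroxide oxidation takes the tetrazolyl sulfide to the sulfone without affecting silyl ether, acetal or ring ether, and it is placed here because no other oxidisable sulfur is yet present.

Step 15
Reactants: 21 sulfone dioxolane
Product: 22 sulfone dithiane (as 21, with 1,3-dithian-2-yl at C6)
Conditions: HS(CH2)3SH (1.5 equiv), BF3·OEt2 (1.5 equiv), CH2Cl2, −20 → 0 °C
Reagents that add atoms: propane-1,3-dithiol, SCCCS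
Why: Lewis-acid transthioacetalisation converts the dioxolane directly into the 1,3-dithiane because the dithiol traps the oxocarbenium ion irreversibly, and the sulfone and the hindered secondary silyl ether should tolerate BF3 at this temperature.

Step 16
Reactants: 3 (S)-2-methylglycidol
Product: 23 (R)-2-methyloxirane-2-carbaldehyde
Conditions: Dess–Martin periodinane (1.2 equiv), NaHCO3, CH2Cl2, 0 °C → rt; filtered through silica (pentane/Et2O), concentrated cold, used at once
Reagents that add atoms: none
Why: Dess–Martin oxidation under buffered, non-aqueous conditions gives the volatile epoxy aldehyde without opening the epoxide, and its quaternary α-carbon can neither enolise nor epimerise (the descriptor changes from S to R only through CIP priorities).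

Step 17
Reactants: 22 sulfone dithiane; 23 (R)-2-methyloxirane-2-carbaldehyde
Product: 24 tert-butyl{[(1R,4S)-5-(1,3-dithian-2-yl)-4-methyl-1-[(2S,5S)-2-methyl-5-[(E)-2-[(2S)-2-methyloxiran-2-yl]ethenyl]-5-(propan-2-yl)oxolan-2-yl]pentyl]oxy}dimethylsilane (seco dithiane vinyl epoxide)
Conditions: 22 and 23 (2 equiv), DME, −78 °C; KHMDS (1.2 equiv) added slowly; −78 °C → rt
Reagents that add atoms: none
Why: Julia–Kocienski olefination under Barbier conditions: the C10 sulfonyl carbanion is trapped by the non-enolisable aldehyde as soon as it forms, which limits β-elimination of the ring oxygen, and Smiles rearrangement with loss of SO2 and the tetrazolone gives the C9=C10 alkene, E being favoured by the potassium/DME pairing and by the fully substituted C8 and C11 on either side; the dithiane C–H is too weakly acidic for the amide base.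

Step 18
Reactants: 24 seco dithiane vinyl epoxide
Product: 26 macrocyclic dithiane alcohol (target locants: C1 OTBS, C6 spiro-1,3-dithiane, C8 OH; 1R,4S,8R,9E,11S,14S), via 2-lithio-1,3-dithiane 25 (not isolated)
Conditions: t-BuLi (1.15 equiv), THF/HMPA (10:1), 0.003 M, −78 °C, 10 min; then −78 → −20 °C over 4 h; aq NH4Cl
Reagents that add atoms: none
Why: tert-Butyllithium in THF/HMPA removes the C6 proton of the 2-alkyl-1,3-dithiane within minutes at −78 °C (the vinyl epoxide has no allylic hydrogens, C8 and C11 both being fully substituted), and on warming at millimolar concentration the lithiated dithiane 25 attacks the epoxide methylene C7 in an SN2 opening that forms C6–C7 and releases the C8 tertiary alkoxide. The closest known reactions are the intermolecular coupling of 2-lithio-2-alkyl-1,3-dithianes with terminal and 2,2-disubstituted epoxides (Corey–Seebach umpolung) and the closure of 14-membered carbocycles by sulfur-stabilised carbanions opening terminal epoxides. The single ring formed, the 14-membered carbocycle, closes in the 14-endo-tet mode by the usual convention for epoxides (attack at the distal carbon C7, both epoxide carbons entering the ring and the oxygen staying on ring carbon C8), which carries no geometric penalty at this ring size. No stereocentre is created: C8 keeps the configuration brought in with 3 because its C–O bond is not touched (the label changes from S to R by priority only), and the other four centres are spectators. The step needs site selectivity for C7 over SN2′ attack at C10, which the fully substituted C11 next to C10 and the 11-membered ring that C10 attack would require should secure, and ring closure over oligomerisation, which high dilution and the chain fold imposed by the cis-oxolane and the E-alkene should secure.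

Step 19
Reactants: 26 macrocyclic dithiane alcohol
Product: 27 macrocyclic dithiane diol (C1 OH, C8 OH)
Conditions: TBAF (3 equiv), THF, rt → 45 °C
Reagents that add atoms: none
Why: Fluoride desilylation is run while C6 is still a dithiane, so the basic fluoride never meets the β-hydroxy ketone, which could open by retro-aldol cleavage.

Step 20
Reactants: 27 macrocyclic dithiane diol
Product: 28 C1 acetate of 27
Conditions: Ac2O (2 equiv), pyridine, DMAP (0.1 equiv), CH2Cl2, 0 °C → rt
Reagents that add atoms: acetic anhydride, CC(=O)OC(C)=O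
Why: DMAP-catalysed acylation discriminates the secondary C1 hydroxyl from the tertiary allylic C8 hydroxyl, which should stay free under these conditions.

Step 21
Reactants: 28 acetate dithiane
Product: 29 CNP0131678.1 (1R,4S,8R,9E,11S,14S)
Conditions: PhI(OCOCF3)2 (1.5 equiv), NaHCO3, MeCN/H2O (9:1), 0 °C
Reagents that add atoms: water, O
Why: Oxidative dithiane hydrolysis: the hypervalent iodine reagent activates sulfur as a sulfonium ion and water delivers the C6 carbonyl within minutes at 0 °C under buffered conditions, so the β-hydroxy ketone meets neither base (retro-aldol) nor strong acid (dehydration), and acetate and alkene are untouched.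

**Compound list**

1 | (R)-(−)-terpinen-4-ol | CC1=CC[C@@](O)(C(C)C)CC1 | starting material
2 | methyl (R)-3-methylglutarate, (3R)-5-methoxy-3-methyl-5-oxopentanoic acid | COC(=O)C[C@H](C)CC(=O)O | starting material
3 | (S)-2-methylglycidol | OC[C@@]1(C)CO1 | starting material
4 | cis-1,2-epoxy-p-menthan-4-ol, epoxide oxygen syn to the hydroxyl (not isolated) | C[C@]12CC[C@](O)(C(C)C)C[C@H]1O2 | intermediate
5 | (1S,2R,4R)-1-methyl-4-(propan-2-yl)-7-oxabicyclo[2.2.1]heptan-2-ol (2-exo-hydroxy-1,4-cineole) | O[C@@H]1C[C@@]2(C(C)C)CC[C@]1(C)O2 | intermediate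
6 | (1S,4R)-1-methyl-4-(propan-2-yl)-7-oxabicyclo[2.2.1]heptan-2-one | O=C1C[C@@]2(C(C)C)CC[C@]1(C)O2 | intermediate
7 | (1S,4S)-1-methyl-4-(propan-2-yl)-7-oxabicyclo[2.2.1]hept-2-en-2-yl trifluoromethanesulfonate | FC(F)(F)S(=O)(=O)OC1=C[C@@]2(C(C)C)CC[C@]1(C)O2 | intermediate
8 | (S)-5-hydroxy-3-methylpentanoic acid (not isolated) | OCC[C@H](C)CC(=O)O | intermediate
9 | (S)-4-methyloxan-2-one | O=C1C[C@@H](C)CCO1 | intermediate
10 | ethyl (R)-5-bromo-3-methylpentanoate | BrCC[C@H](C)CC(=O)OCC | intermediate
11 | (R)-5-bromo-3-methylpentanal | BrCC[C@H](C)CC=O | intermediate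
12 | (R)-2-(4-bromo-2-methylbutyl)-1,3-dioxolane | BrCC[C@H](C)CC1OCCO1 | intermediate
13 | (R)-[4-(1,3-dioxolan-2-yl)-3-methylbutyl]zinc bromide (not isolated) | Br[Zn]CC[C@H](C)CC1OCCO1 | intermediate
14 | 2-[(2S)-2-methyl-4-[(1S,4S)-1-methyl-4-(propan-2-yl)-7-oxabicyclo[2.2.1]hept-2-en-2-yl]butyl]-1,3-dioxolane | C1(CC[C@H](C)CC3OCCO3)=C[C@@]2(C(C)C)CC[C@]1(C)O2 | intermediate
15 | ozonide (1,2,4-trioxolane) of 14, configuration at the two trioxolane carbons not defined (not isolated) | CC(C)[C@]12CC[C@](C)(O1)C1(CC[C@H](C)CC3OCCO3)OOC2O1 | intermediate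
16 | (2S,5S)-5-[(4S)-5-(1,3-dioxolan-2-yl)-4-methylpentanoyl]-5-methyl-2-(propan-2-yl)oxolane-2-carbaldehyde | O=C[C@@]1(C(C)C)CC[C@](C)(O1)C(=O)CC[C@H](C)CC1OCCO1 | intermediate
17 | (1R,4S)-5-(1,3-dioxolan-2-yl)-1-[(2S,5S)-5-(hydroxymethyl)-2-methyl-5-(propan-2-yl)oxolan-2-yl]-4-methylpentan-1-ol | OC[C@@]1(C(C)C)CC[C@](C)(O1)[C@H](O)CC[C@H](C)CC1OCCO1 | intermediate
18 | bis(tert-butyldimethylsilyl) ether of 17 | CC(C)(C)[Si](C)(C)OC[C@@]1(C(C)C)CC[C@](C)(O1)[C@H](O[Si](C)(C)C(C)(C)C)CC[C@H](C)CC1OCCO1 | intermediate
19 | [(2S,5S)-5-[(1R,4S)-1-(tert-butyldimethylsilyloxy)-5-(1,3-dioxolan-2-yl)-4-methylpentyl]-5-methyl-2-(propan-2-yl)oxolan-2-yl]methanol | OC[C@@]1(C(C)C)CC[C@](C)(O1)[C@H](O[Si](C)(C)C(C)(C)C)CC[C@H](C)CC1OCCO1 | intermediate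
20 | 1-phenyl-1H-tetrazol-5-yl sulfide of 19 (S at C10) | c1ccc(cc1)-n1nnnc1SC[C@@]1(C(C)C)CC[C@](C)(O1)[C@H](O[Si](C)(C)C(C)(C)C)CC[C@H](C)CC1OCCO1 | intermediate
21 | 1-phenyl-1H-tetrazol-5-yl sulfone, C6 dioxolane | c1ccc(cc1)-n1nnnc1S(=O)(=O)C[C@@]1(C(C)C)CC[C@](C)(O1)[C@H](O[Si](C)(C)C(C)(C)C)CC[C@H](C)CC1OCCO1 | intermediate
22 | 1-phenyl-1H-tetrazol-5-yl sulfone, C6 1,3-dithiane | c1ccc(cc1)-n1nnnc1S(=O)(=O)C[C@@]1(C(C)C)CC[C@](C)(O1)[C@H](O[Si](C)(C)C(C)(C)C)CC[C@H](C)CC1SCCCS1 | intermediate
23 | (R)-2-methyloxirane-2-carbaldehyde | O=C[C@@]1(C)CO1 | intermediate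
24 | seco dithiane vinyl epoxide (1R,4S,8S,9E,11S,14S in target locants; C1 OTBS, C6 dithiane, C7–C8 epoxide) | CC(C)(C)[Si](C)(C)O[C@H](CC[C@H](C)CC1SCCCS1)[C@]2(C)CC[C@@](/C=C/[C@@]3(C)CO3)(C(C)C)O2 | intermediate
25 | 2-lithio-1,3-dithiane derived from 24, lithium at C6 (not isolated) | CC(C)(C)[Si](C)(C)O[C@H](CC[C@H](C)CC1([Li])SCCCS1)[C@]2(C)CC[C@@](/C=C/[C@@]3(C)CO3)(C(C)C)O2 | intermediate
26 | macrocycle, C1 OTBS, C6 spiro-1,3-dithiane, C8 OH (1R,4S,8R,9E,11S,14S) | CC(C)(C)[Si](C)(C)O[C@@H]1CC[C@H](C)CC2(SCCCS2)C[C@@](C)(O)/C=C/[C@@]3(C(C)C)CC[C@]1(C)O3 | intermediate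
27 | macrocycle, C1 OH, C6 spiro-1,3-dithiane, C8 OH | O[C@@H]1CC[C@H](C)CC2(SCCCS2)C[C@@](C)(O)/C=C/[C@@]3(C(C)C)CC[C@]1(C)O3 | intermediate
28 | macrocycle, C1 OAc, C6 spiro-1,3-dithiane, C8 OH | CC(=O)O[C@@H]1CC[C@H](C)CC2(SCCCS2)C[C@@](C)(O)/C=C/[C@@]3(C(C)C)CC[C@]1(C)O3 | intermediate
29 | CNP0131678.1 (1R,4S,8R,9E,11S,14S) | CC(=O)O[C@@H]1CC[C@H](C)CC(=O)C[C@@](C)(O)/C=C/[C@@]2(C(C)C)CC[C@]1(C)O2 | target

**Count**

Total steps: 21. Longest linear sequence: 17 steps (2 → 29 through steps 4–15 and 17–21).

**Steps most likely to fail**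

1. Step 18 (macrocyclisation). What may go wrong: tert-butyllithium may add to the epoxide or metalate incompletely at millimolar concentration, and intermolecular epoxide opening may outpace ring closure and give oligomers. The fallback forms the same C6–C7 bond and ring by an intramolecular nitrile oxide–alkene cycloaddition; it sets out from 21 and comes back at 29.
   - Julia–Kocienski olefination of 21 with methacrolein (KHMDS, DME, −78 °C) gives the (E)-diene dioxolane F1.
   - Mild acid (PPTS, aqueous acetone) frees the C6 aldehyde F2, and hydroxylamine hydrochloride in pyridine gives the aldoxime F3.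
   - Aqueous NaOCl in CH2Cl2 at high dilution generates the C6 nitrile oxide, which adds across the 1,1-disubstituted C7=C8 alkene with oxygen going to the more substituted C8, closing the carbocycle as the isoxazoline F4.
   - C8 is then set by the facial selectivity of the cycloaddition and not by a building block, so the (8S) epimer F5 has to be separated at this stage.
   - Mo(CO)6 in wet acetonitrile cleaves the N–O bond and hydrolyses the imine to the β-hydroxy ketone F6.
   - HF·pyridine removes the silyl ether to give the diol ketone F7, and acetylation as in step 20 gives 29.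

2. Step 17 (Julia–Kocienski). What may go wrong: the C10 sulfonyl carbanion may expel the ring oxygen by β-elimination and open the oxolane, the neopentyl carbanion may add too slowly, and the volatile aldehyde may be lost or hydrated. The fallback avoids any carbanion at C10; it sets out from 19 and comes back at 24.
   - Transthioacetalisation of 19 (propane-1,3-dithiol, BF3·OEt2) gives the dithiane alcohol F8.
   - Parikh–Doering oxidation gives the C10 aldehyde F9.
   - Wittig olefination with 1-(triphenylphosphoranylidene)propan-2-one in hot toluene gives the (E)-enone F10.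
   - Corey–Chaykovsky epoxidation with dimethylsulfonium methylide adds to the ketone to give 24 together with its C8 epimer F11.
   - The remote stereocentres offer no facial bias here, so both epimers are expected and must be separated by chromatography; this route gives up the building-block control of C8.

3. Step 13 (Mitsunobu at C10). What may go wrong: SN2 displacement at the neopentyl C10 may be too slow, so that the alkoxyphosphonium ion is consumed by the hydrazide instead. The fallback sets out from 19 and comes back at 20: triflation (Tf2O, 2,6-lutidine, CH2Cl2, −78 °C) gives the triflate F12, which is displaced by sodium 1-phenyl-1H-tetrazole-5-thiolate in DMF at rt to give 20.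

**Further compounds**

F1 | step 18 | (E)-diene from 21 and methacrolein: C1 OTBS, C6 dioxolane, C10=C9–C8(Me)=C7H2 | CC(C)(C)[Si](C)(C)O[C@H](CC[C@H](C)CC1OCCO1)[C@]2(C)CC[C@@](/C=C/C(C)=C)(C(C)C)O2
F2 | step 18 | C6 aldehyde from F1 | CC(C)(C)[Si](C)(C)O[C@H](CC[C@H](C)CC=O)[C@]2(C)CC[C@@](/C=C/C(C)=C)(C(C)C)O2
F3 | step 18 | C6 aldoxime from F2 (E/Z mixture) | CC(C)(C)[Si](C)(C)O[C@H](CC[C@H](C)CC=NO)[C@]2(C)CC[C@@](/C=C/C(C)=C)(C(C)C)O2
F4 | step 18 | (8R)-macrocyclic isoxazoline, C6=N–O–C8, C1 OTBS | CC(C)(C)[Si](C)(C)O[C@@H]1CC[C@H](C)CC2=NO[C@](C)(C2)/C=C/[C@@]3(C(C)C)CC[C@]1(C)O3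
F5 | step 18 | (8S)-epimer of F4 | CC(C)(C)[Si](C)(C)O[C@@H]1CC[C@H](C)CC2=NO[C@@](C)(C2)/C=C/[C@@]3(C(C)C)CC[C@]1(C)O3
F6 | step 18 | macrocyclic β-hydroxy ketone, C1 OTBS | CC(C)(C)[Si](C)(C)O[C@@H]1CC[C@H](C)CC(=O)C[C@@](C)(O)/C=C/[C@@]2(C(C)C)CC[C@]1(C)O2
F7 | step 18 | deacetyl target, C1 OH, C8 OH, C6 ketone | O[C@@H]1CC[C@H](C)CC(=O)C[C@@](C)(O)/C=C/[C@@]2(C(C)C)CC[C@]1(C)O2
F8 | step 17 | dithiane analogue of 19, C10 OH | OC[C@@]1(C(C)C)CC[C@](C)(O1)[C@H](O[Si](C)(C)C(C)(C)C)CC[C@H](C)CC1SCCCS1
F9 | step 17 | C10 aldehyde from F8 | O=C[C@@]1(C(C)C)CC[C@](C)(O1)[C@H](O[Si](C)(C)C(C)(C)C)CC[C@H](C)CC1SCCCS1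
F10 | step 17 | (E)-enone, C10=C9–C8(=O)–CH3 | CC(=O)/C=C/[C@@]1(C(C)C)CC[C@](C)(O1)[C@H](O[Si](C)(C)C(C)(C)C)CC[C@H](C)CC1SCCCS1
F11 | step 17 | C8 epimer of 24 | CC(C)(C)[Si](C)(C)O[C@H](CC[C@H](C)CC1SCCCS1)[C@]2(C)CC[C@@](/C=C/[C@]3(C)CO3)(C(C)C)O2
F12 | step 13 | C10 trifluoromethanesulfonate of 19 | FC(F)(F)S(=O)(=O)OC[C@@]1(C(C)C)CC[C@](C)(O1)[C@H](O[Si](C)(C)C(C)(C)C)CC[C@H](C)CC1OCCO1
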